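**Plan**

1. Retrosynthesis: after global desilylation, the C5–C9 and C3–C4 bonds are cut together. This unfolds the bicyclo[3.3.1]nonane-2,4,9-trione into a dearomatised 6-aryl-2H-pyran-2,4(3H)-dione (C9 = lactone carbonyl, C2 = ring ketone, C3 = ring CH, C1 = quaternary ring carbon) whose C1 chain ends in the C5 methyl ester (C4).
2. Enabling feature: ring C1–C2–C3–C4–C5–C9 is a cyclohexane-1,3,5-trione, a doubly C-alkylated acylphloroglucinol. C5 lies between the acyl carbons C9 and C4, and C3 between C2 and the aroyl carbonyl, so both bonds are enolate–acyl (Claisen) bonds, as in the polyketide biosynthesis of the benzophenone ring.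
3. Earlier cuts: C1–prenyl (O-to-C shift that dearomatises a 4-prenyloxy-2-pyrone), C5=C6 (olefination joining aldehyde 12 and phosphonate 20), C7–prenyl (auxiliary alkylation), C1–C8 (addition of a 4-hydroxy-2-pyrone to isopropylidene Meldrum's acid), pyrone ring (aryl ketone plus malonyl dichloride).
4. Forward ring order: pyrone ring; fused δ-lactone as a temporary ring, opened by the auxiliary; chain assembly; dearomatisation; then the cyclohexanone ring (C5–C9) and the trione ring (C3–C4) in one flask.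
5. Stereochemistry: C7 from the oxazolidinone auxiliary, C2' from Rh/(S)-BINAP conjugate addition, C4' from CBS reduction, C1 from the chiral palladium catalyst, C5 from the ring constraint of the bicycle (dictated by C1).

Key step: step 17

Locants: bicyclo[3.3.1]nonane numbering of the target is used throughout (C1 prenyl, C2 C=O, C3 aroyl, C4 enol carbon, C5 side chain, C6 CH2, C7 prenyl, C8 CMe2, C9 bridging C=O; side chain C1' CH2, C2' CH-isopropenyl, C3' CH2, C4' CHOH).

Assumption: the sense of induction of the chiral palladium catalyst on the new pyronolate of step 16 cannot be predicted with certainty; the ligand enantiomer is chosen to give the (3S)-pyran-2,4-dione 23.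

Compounds 20–23 are carried as mixtures at the future C5 (21 also as an E/Z mixture); these converge in step 17.

**Route**

Step 1
Reactants: 1 1-(3,4-dihydroxyphenyl)ethan-1-one
Product: 2 1-[3,4-bis(triisopropylsilyloxy)phenyl]ethan-1-one
Conditions: i-Pr3SiCl (2.5 equiv), imidazole, DMF, 40 °C
Reagents that add atoms: chlorotriisopropylsilane, CC(C)[Si](Cl)(C(C)C)C(C)C
Why: Standard silylation of phenols; the bulky aryl silyl ethers should survive the amide bases, the borohydride and the palladium and copper steps and leave with the alkyl silyl ether at the end.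

Step 2
Reactants: 2 1-[3,4-bis(triisopropylsilyloxy)phenyl]ethan-1-one
Product: 4 6-[3,4-bis(triisopropylsilyloxy)phenyl]-4-hydroxy-2H-pyran-2-one, via trimethylsilyl enol ether 3 (not isolated)
Conditions: LiN(SiMe3)2, Me3SiCl, THF, −78 → 0 °C; evaporation; malonyl dichloride, Et2O, −78 °C → rt
Reagents that add atoms: malonyl dichloride, O=C(Cl)CC(=O)Cl; chlorotrimethylsilane, C[Si](C)(C)Cl (silyl group of 3)
Why: C-acylation of the silyl enol ether by malonyl dichloride and O-acylation of the resulting enol by the second acid chloride should close the 4-hydroxy-2-pyrone (silyl enol ether/malonyl dichloride pyrone synthesis).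

Step 3
Reactants: 4 6-[3,4-bis(triisopropylsilyloxy)phenyl]-4-hydroxy-2H-pyran-2-one; 5 2,2-dimethyl-5-(propan-2-ylidene)-1,3-dioxane-4,6-dione
Product: 6 7-[3,4-bis(triisopropylsilyloxy)phenyl]-4,4-dimethyl-3,4-dihydro-2H,5H-pyrano[4,3-b]pyran-2,5-dione
Conditions: Yb(OTf)3 (10 mol %), MeNO2, 90 °C
Reagents that add atoms: none
Why: Conjugate addition of the nucleophilic pyrone C3 to the alkylidene Meldrum's acid creates the quaternary CMe2 carbon (C8, bonded to the future C1), and the 4-OH then acylates itself on the Meldrum ring with loss of acetone and CO2 (Michael addition/lactonisation known for phenols and 4-hydroxypyrones).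

Step 4
Reactants: 6 7-[3,4-bis(triisopropylsilyloxy)phenyl]-4,4-dimethyl-3,4-dihydro-2H,5H-pyrano[4,3-b]pyran-2,5-dione; 7 (4S)-4-benzyl-1,3-oxazolidin-2-one
Product: 9 (4S)-4-benzyl-3-[(2S)-2-{2-[6-(3,4-bis(triisopropylsilyloxy)phenyl)-4-hydroxy-2-oxo-2H-pyran-3-yl]propan-2-yl}-5-methylhex-4-enoyl]-1,3-oxazolidin-2-one, via ring-opened lithium pyronolate imide 8 (not isolated)
Conditions: 7, n-BuLi, THF, −78 °C; 6, −78 → 0 °C; NaN(SiMe3)2, −78 °C; prenyl bromide, −78 → −30 °C; aq. NH4Cl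
Reagents that add atoms: 1-bromo-3-methylbut-2-ene, CC(C)=CCBr
Why: The lithiated auxiliary should open the enol δ-lactone (acyl transfer to the much weaker pyronolate base), and the chelated sodium Z-enolate of the imide is prenylated on the face opposite the benzyl group (Evans alkylation), which sets C7.

Step 5
Reactants: 9 (4S)-4-benzyl-3-[(2S)-2-{2-[6-(3,4-bis(triisopropylsilyloxy)phenyl)-4-hydroxy-2-oxo-2H-pyran-3-yl]propan-2-yl}-5-methylhex-4-enoyl]-1,3-oxazolidin-2-one
Product: 10 6-[3,4-bis(triisopropylsilyloxy)phenyl]-4-hydroxy-3-[(3S)-3-(hydroxymethyl)-2,6-dimethylhept-5-en-2-yl]-2H-pyran-2-one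
Conditions: LiBH4, H2O (1 equiv), Et2O, 0 °C
Reagents that add atoms: none
Why: Reductive cleavage of the N-acyloxazolidinone to the primary alcohol; the pyrone is protected in the flask as its unreactive lithium pyronolate, and auxiliary 7 is recovered.

Step 6
Reactants: 10 6-[3,4-bis(triisopropylsilyloxy)phenyl]-4-hydroxy-3-[(3S)-3-(hydroxymethyl)-2,6-dimethylhept-5-en-2-yl]-2H-pyran-2-one
Product: 11 6-[3,4-bis(triisopropylsilyloxy)phenyl]-3-[(3S)-3-(hydroxymethyl)-2,6-dimethylhept-5-en-2-yl]-4-[(3-methylbut-2-en-1-yl)oxy]-2H-pyran-2-one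
Conditions: prenyl bromide, K2CO3, acetone, 40 °C
Reagents that add atoms: 1-bromo-3-methylbut-2-ene, CC(C)=CCBr
Why: Carbonate deprotonates only the acidic pyrone OH (a vinylogous carboxylic acid) and the tert-alkyl group at C3 blocks C-alkylation, so Williamson O-alkylation parks on oxygen the prenyl group that later moves to C1; a 2-O-prenyl isomer, if formed, would ionise to the same pyronolate in step 16.

Step 7
Reactants: 11 6-[3,4-bis(triisopropylsilyloxy)phenyl]-3-[(3S)-3-(hydroxymethyl)-2,6-dimethylhept-5-en-2-yl]-4-[(3-methylbut-2-en-1-yl)oxy]-2H-pyran-2-one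
Product: 12 (2S)-2-{2-[6-(3,4-bis(triisopropylsilyloxy)phenyl)-4-[(3-methylbut-2-en-1-yl)oxy]-2-oxo-2H-pyran-3-yl]propan-2-yl}-5-methylhex-4-enal
Conditions: SO3·pyridine, DMSO, i-Pr2NEt, CH2Cl2, 0 °C
Reagents that add atoms: none
Why: Parikh–Doering oxidation under mild, cold conditions, so the α-stereocentre (shielded by the neighbouring quaternary carbon) should not epimerise.

Step 8
Reactants: 13 furan-2(5H)-one
Product: 14 (4S)-4-(prop-1-en-2-yl)oxolan-2-one
Conditions: [Rh(cod)2]PF6 (3 mol %), (S)-BINAP (3.3 mol %), potassium isopropenyltrifluoroborate, toluene/H2O (20:1), 100 °C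
Reagents that add atoms: potassium trifluoro(prop-1-en-2-yl)borate, [K+].C=C(C)[B-](F)(F)F
Why: Rh/BINAP-catalysed asymmetric 1,4-addition of an alkenylboron reagent to an unsaturated lactone (Hayashi–Miyaura reaction); (S)-BINAP should deliver the alkenyl group to the same enone face as in the cyclohexenone model, giving the (S)-lactone and thus C2'.

Step 9
Reactants: 14 (4S)-4-(prop-1-en-2-yl)oxolan-2-one
Product: 15 (5S)-5-(hydroxymethyl)-2,6-dimethylhepta-1,6-dien-3-one
Conditions: 2-bromopropene, t-BuLi (2 equiv), Et2O, −78 °C; then 14, −78 °C; AcOH quench at −78 °C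
Reagents that add atoms: isopropenyllithium (from 2-bromopropene and t-BuLi), [Li]C(C)=C
Why: The tetrahedral lithium lactolate is stable at −78 °C, so one alkenyllithium adds and the hydroxy enone is released only on quench (mono-addition of an organolithium to a lactone).

Step 10
Reactants: 15 (5S)-5-(hydroxymethyl)-2,6-dimethylhepta-1,6-dien-3-one
Product: 16 (5S)-5-(iodomethyl)-2,6-dimethylhepta-1,6-dien-3-one
Conditions: I2, PPh3, imidazole, CH2Cl2, 0 °C
Reagents that add atoms: iodine, [I][I]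
Why: Appel-type iodination of the only hydroxyl group, placed before the reduction so that no second alcohol competes.

Step 11
Reactants: 16 (5S)-5-(iodomethyl)-2,6-dimethylhepta-1,6-dien-3-one
Product: 17 (3R,5S)-5-(iodomethyl)-2,6-dimethylhepta-1,6-dien-3-ol
Conditions: (S)-2-methyl-CBS-oxazaborolidine (0.2 equiv), catecholborane, toluene, −78 °C
Reagents that add atoms: none
Why: Corey–Bakshi–Shibata reduction in which the isopropenyl group acts as the large substituent, so the (S)-catalyst should give the (R)-allylic alcohol (C4') under reagent control, while catecholborane leaves the 1,1-disubstituted alkenes untouched.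

Step 12
Reactants: 17 (3R,5S)-5-(iodomethyl)-2,6-dimethylhepta-1,6-dien-3-ol
Product: 18 tert-butyl{[(3R,5S)-5-(iodomethyl)-2,6-dimethylhepta-1,6-dien-3-yl]oxy}dimethylsilane
Conditions: t-BuMe2SiOTf, 2,6-lutidine, CH2Cl2, −78 °C
Reagents that add atoms: tert-butyldimethylsilyl trifluoromethanesulfonate, CC(C)(C)[Si](C)(C)OS(=O)(=O)C(F)(F)F
Why: Silylation with a non-nucleophilic base leaves the primary iodide alone.

Step 13
Reactants: 18 tert-butyl{[(3R,5S)-5-(iodomethyl)-2,6-dimethylhepta-1,6-dien-3-yl]oxy}dimethylsilane; 19 trimethyl phosphonoacetate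
Product: 20 methyl (4R,6R)-6-[(tert-butyldimethylsilyl)oxy]-2-(dimethoxyphosphoryl)-7-methyl-4-(prop-1-en-2-yl)oct-7-enoate (both C2 epimers)
Conditions: 19 (2 equiv), NaH (1.9 equiv), DMF, 0 °C; 18, 55 °C
Reagents that add atoms: none
Why: SN2 alkylation of the soft phosphonoacetate anion by the primary iodide; the new centre (future C5) forms as a mixture, which is harmless because it is planarised in steps 14 and 17.

Step 14
Reactants: 12 (2S)-2-{2-[6-(3,4-bis(triisopropylsilyloxy)phenyl)-4-[(3-methylbut-2-en-1-yl)oxy]-2-oxo-2H-pyran-3-yl]propan-2-yl}-5-methylhex-4-enal; 20 methyl (4R,6R)-6-[(tert-butyldimethylsilyl)oxy]-2-(dimethoxyphosphoryl)-7-methyl-4-(prop-1-en-2-yl)oct-7-enoate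
Product: 21 methyl (4R)-4-{2-[6-(3,4-bis(triisopropylsilyloxy)phenyl)-4-[(3-methylbut-2-en-1-yl)oxy]-2-oxo-2H-pyran-3-yl]propan-2-yl}-2-{(2S,4R)-4-[(tert-butyldimethylsilyl)oxy]-5-methyl-2-(prop-1-en-2-yl)hex-5-en-1-yl}-7-methylocta-2,6-dienoate (E/Z mixture)
Conditions: 20, NaH, THF, 0 °C; 12, 0 → 40 °C
Reagents that add atoms: none
Why: Horner–Wadsworth–Emmons olefination joins the two fragments at C5=C6; the alkene geometry is irrelevant because the double bond is reduced in the next step.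

Step 15
Reactants: 21 methyl (4R)-4-{2-[6-(3,4-bis(triisopropylsilyloxy)phenyl)-4-[(3-methylbut-2-en-1-yl)oxy]-2-oxo-2H-pyran-3-yl]propan-2-yl}-2-{(2S,4R)-4-[(tert-butyldimethylsilyl)oxy]-5-methyl-2-(prop-1-en-2-yl)hex-5-en-1-yl}-7-methylocta-2,6-dienoate
Product: 22 methyl (4R)-4-{2-[6-(3,4-bis(triisopropylsilyloxy)phenyl)-4-[(3-methylbut-2-en-1-yl)oxy]-2-oxo-2H-pyran-3-yl]propan-2-yl}-2-{(2S,4R)-4-[(tert-butyldimethylsilyl)oxy]-5-methyl-2-(prop-1-en-2-yl)hex-5-en-1-yl}-7-methyloct-6-enoate (both C2 epimers)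
Conditions: Cu(OAc)2·H2O (5 mol %), 1,2-bis(diphenylphosphino)benzene (5 mol %), (EtO)2MeSiH, t-BuOH, toluene, rt
Reagents that add atoms: none
Why: Ligand-accelerated copper hydride 1,4-reduction should select the α,β-unsaturated ester over the isolated alkenes and the electron-rich 4-alkoxy-2-pyrone; C5 again forms as a mixture.

Step 16
Reactants: 22 methyl (4R)-4-{2-[6-(3,4-bis(triisopropylsilyloxy)phenyl)-4-[(3-methylbut-2-en-1-yl)oxy]-2-oxo-2H-pyran-3-yl]propan-2-yl}-2-{(2S,4R)-4-[(tert-butyldimethylsilyl)oxy]-5-methyl-2-(prop-1-en-2-yl)hex-5-en-1-yl}-7-methyloct-6-enoate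
Product: 23 methyl (4R)-4-{2-[(3S)-6-(3,4-bis(triisopropylsilyloxy)phenyl)-3-(3-methylbut-2-en-1-yl)-2,4-dioxo-3,4-dihydro-2H-pyran-3-yl]propan-2-yl}-2-{(2S,4R)-4-[(tert-butyldimethylsilyl)oxy]-5-methyl-2-(prop-1-en-2-yl)hex-5-en-1-yl}-7-methyloct-6-enoate (both C2 epimers)
Conditions: Pd2(dba)3·CHCl3 (2.5 mol %), trans-N,N'-(cyclohexane-1,2-diyl)bis[2-(diphenylphosphino)benzamide] (7.5 mol %, the antipode that furnishes the 3S dione), toluene, 0 °C → rt
Reagents that add atoms: none
Why: Proposed new method: zerovalent palladium should ionise the pyronyl prenyl ether (the pyronolate is a carboxylate-like leaving group) to an ion pair of the prenyl–palladium cation and the ambident pyronolate, in which O-attack is reversible whereas attack of C3 on the unhindered CH2 terminus gives the non-aromatic 3,3-disubstituted pyran-2,4-dione, and the chiral pocket of the ligand selects the face of the planar pyronolate, so the quaternary centre C1 is set under catalyst control; the closest known reactions are the palladium-catalysed 1,3 O-to-C allyl shift of allyl enol ethers of 1,3-dicarbonyl compounds and the asymmetric allylic alkylation of enolates released from allyl enol carbonates.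

Step 17
Reactants: 23 methyl (4R)-4-{2-[(3S)-6-(3,4-bis(triisopropylsilyloxy)phenyl)-3-(3-methylbut-2-en-1-yl)-2,4-dioxo-3,4-dihydro-2H-pyran-3-yl]propan-2-yl}-2-{(2S,4R)-4-[(tert-butyldimethylsilyl)oxy]-5-methyl-2-(prop-1-en-2-yl)hex-5-en-1-yl}-7-methyloct-6-enoate
Product: 25 (1R,5R,7R)-3-[3,4-bis(triisopropylsilyloxy)benzoyl]-5-{(2S,4R)-4-[(tert-butyldimethylsilyl)oxy]-5-methyl-2-(prop-1-en-2-yl)hex-5-en-1-yl}-4-hydroxy-8,8-dimethyl-1,7-bis(3-methylbut-2-en-1-yl)bicyclo[3.3.1]non-3-ene-2,9-dione, via monocyclic keto ester 24 (not isolated)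
Conditions: KN(SiMe3)2 (2.2 equiv), THF (0.01 M), −78 °C → rt; AcOH quench
Reagents that add atoms: none
Why: Proposed new method: deprotonation at the only acidic C–H gives the C5 ester enolate, which attacks the enol-lactone carbonyl C9 of the pyran-2,4-dione, so that collapse of the tetrahedral intermediate forms C5–C9 and releases the ring oxygen as the potassium enolate of an aroylacetyl group on C1, whose central carbon C3 then attacks the ester carbonyl C4 held cis on the new cyclohexanone and forms C3–C4 with loss of methoxide, the tricarbonyl product being deprotonated at once. The closest known reactions are the Dieckmann condensation of an ester enolate onto an enol-ester acyl donor and the Claisen cyclisation of 3,5-diketo esters to acylphloroglucinols, the benzophenone-forming step of the biosynthesis. The cyclohexanone ring closes in the 6-(enolexo)-exo-trig mode and the trione ring in the 6-(enolendo)-exo-trig mode. C5 is the only new stereocentre and is controlled by C1 through the bicyclo[3.3.1] ring constraint, because only the epimer with C4 cis to the C2 acyl group can bridge, while the other Dieckmann epimer should be reopened by retro-Dieckmann attack of the methoxide set free; C1 and C7 are untouched, so the C7 prenyl group ends endo as required. The step needs attack at C9 instead of C2 and C- instead of O-acylation at C4, and this is secured because only C9 carries a leaving group, aldol addition to the vinylogous-ester ketone C2 and O-acylation are reversible, and only the C3-acylated product leaves the equilibrium as its enolate.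

Step 18
Reactants: 25 (1R,5R,7R)-3-[3,4-bis(triisopropylsilyloxy)benzoyl]-5-{(2S,4R)-4-[(tert-butyldimethylsilyl)oxy]-5-methyl-2-(prop-1-en-2-yl)hex-5-en-1-yl}-4-hydroxy-8,8-dimethyl-1,7-bis(3-methylbut-2-en-1-yl)bicyclo[3.3.1]non-3-ene-2,9-dione
Product: 26 (1R,5R,7R)-3-(3,4-dihydroxybenzoyl)-4-hydroxy-5-[(2S,4R)-4-hydroxy-5-methyl-2-(prop-1-en-2-yl)hex-5-en-1-yl]-8,8-dimethyl-1,7-bis(3-methylbut-2-en-1-yl)bicyclo[3.3.1]non-3-ene-2,9-dione
Conditions: Bu4NF (6 equiv), AcOH (6 equiv), THF, 0 °C → rt, argon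
Reagents that add atoms: none
Why: Buffered fluoride should remove the two aryl silyl ethers and the secondary silyl ether without acid (which would cyclise the C4 enol onto a prenyl group) and without strong base (which would expose the catechol to oxidation).

**Compound list**

1 | 1-(3,4-dihydroxyphenyl)ethan-1-one | CC(=O)c1ccc(O)c(O)c1 | starting material
2 | 1-[3,4-bis(triisopropylsilyloxy)phenyl]ethan-1-one | CC(=O)c1ccc(O[Si](C(C)C)(C(C)C)C(C)C)c(O[Si](C(C)C)(C(C)C)C(C)C)c1 | intermediate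
3 | {1-[3,4-bis(triisopropylsilyloxy)phenyl]ethenyloxy}trimethylsilane (not isolated) | C=C(O[Si](C)(C)C)c1ccc(O[Si](C(C)C)(C(C)C)C(C)C)c(O[Si](C(C)C)(C(C)C)C(C)C)c1 | intermediate
4 | 6-[3,4-bis(triisopropylsilyloxy)phenyl]-4-hydroxy-2H-pyran-2-one | O=C1C=C(O)C=C(c2ccc(O[Si](C(C)C)(C(C)C)C(C)C)c(O[Si](C(C)C)(C(C)C)C(C)C)c2)O1 | intermediate
5 | 2,2-dimethyl-5-(propan-2-ylidene)-1,3-dioxane-4,6-dione | CC(C)=C1C(=O)OC(C)(C)OC1=O | starting material
6 | 7-[3,4-bis(triisopropylsilyloxy)phenyl]-4,4-dimethyl-3,4-dihydro-2H,5H-pyrano[4,3-b]pyran-2,5-dione | O=C1CC(C)(C)C2=C(O1)C=C(c3ccc(O[Si](C(C)C)(C(C)C)C(C)C)c(O[Si](C(C)C)(C(C)C)C(C)C)c3)OC2=O | intermediate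
7 | (4S)-4-benzyl-1,3-oxazolidin-2-one | O=C1OC[C@H](Cc2ccccc2)N1 | starting material
8 | (4S)-4-benzyl-3-{3-[6-(3,4-bis(triisopropylsilyloxy)phenyl)-4-hydroxy-2-oxo-2H-pyran-3-yl]-3-methylbutanoyl}-1,3-oxazolidin-2-one (present as lithium pyronolate, not isolated) | O=C1OC[C@H](Cc2ccccc2)N1C(=O)CC(C)(C)C1=C(O)C=C(c2ccc(O[Si](C(C)C)(C(C)C)C(C)C)c(O[Si](C(C)C)(C(C)C)C(C)C)c2)OC1=O | intermediate
9 | (4S)-4-benzyl-3-[(2S)-2-{2-[6-(3,4-bis(triisopropylsilyloxy)phenyl)-4-hydroxy-2-oxo-2H-pyran-3-yl]propan-2-yl}-5-methylhex-4-enoyl]-1,3-oxazolidin-2-one | O=C1OC[C@H](Cc2ccccc2)N1C(=O)[C@@H](CC=C(C)C)C(C)(C)C1=C(O)C=C(c2ccc(O[Si](C(C)C)(C(C)C)C(C)C)c(O[Si](C(C)C)(C(C)C)C(C)C)c2)OC1=O | intermediate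
10 | 6-[3,4-bis(triisopropylsilyloxy)phenyl]-4-hydroxy-3-[(3S)-3-(hydroxymethyl)-2,6-dimethylhept-5-en-2-yl]-2H-pyran-2-one | OC[C@@H](CC=C(C)C)C(C)(C)C1=C(O)C=C(c2ccc(O[Si](C(C)C)(C(C)C)C(C)C)c(O[Si](C(C)C)(C(C)C)C(C)C)c2)OC1=O | intermediate
11 | 6-[3,4-bis(triisopropylsilyloxy)phenyl]-3-[(3S)-3-(hydroxymethyl)-2,6-dimethylhept-5-en-2-yl]-4-[(3-methylbut-2-en-1-yl)oxy]-2H-pyran-2-one | OC[C@@H](CC=C(C)C)C(C)(C)C1=C(OCC=C(C)C)C=C(c2ccc(O[Si](C(C)C)(C(C)C)C(C)C)c(O[Si](C(C)C)(C(C)C)C(C)C)c2)OC1=O | intermediate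
12 | (2S)-2-{2-[6-(3,4-bis(triisopropylsilyloxy)phenyl)-4-[(3-methylbut-2-en-1-yl)oxy]-2-oxo-2H-pyran-3-yl]propan-2-yl}-5-methylhex-4-enal | O=C[C@@H](CC=C(C)C)C(C)(C)C1=C(OCC=C(C)C)C=C(c2ccc(O[Si](C(C)C)(C(C)C)C(C)C)c(O[Si](C(C)C)(C(C)C)C(C)C)c2)OC1=O | intermediate
13 | furan-2(5H)-one | O=C1C=CCO1 | starting material
14 | (4S)-4-(prop-1-en-2-yl)oxolan-2-one | C=C(C)[C@@H]1CC(=O)OC1 | intermediate
15 | (5S)-5-(hydroxymethyl)-2,6-dimethylhepta-1,6-dien-3-one | C=C(C)[C@H](CC(=O)C(C)=C)CO | intermediate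
16 | (5S)-5-(iodomethyl)-2,6-dimethylhepta-1,6-dien-3-one | C=C(C)[C@H](CC(=O)C(C)=C)CI | intermediate
17 | (3R,5S)-5-(iodomethyl)-2,6-dimethylhepta-1,6-dien-3-ol | C=C(C)[C@H](C[C@@H](O)C(C)=C)CI | intermediate
18 | tert-butyl{[(3R,5S)-5-(iodomethyl)-2,6-dimethylhepta-1,6-dien-3-yl]oxy}dimethylsilane | C=C(C)[C@H](C[C@@H](O[Si](C)(C)C(C)(C)C)C(C)=C)CI | intermediate
19 | trimethyl phosphonoacetate | COC(=O)CP(=O)(OC)OC | starting material
20 | methyl (4R,6R)-6-[(tert-butyldimethylsilyl)oxy]-2-(dimethoxyphosphoryl)-7-methyl-4-(prop-1-en-2-yl)oct-7-enoate (both C2 epimers) | COC(=O)C(C[C@H](C(C)=C)C[C@@H](O[Si](C)(C)C(C)(C)C)C(C)=C)P(=O)(OC)OC | intermediate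
21 | methyl (4R)-4-{2-[6-(3,4-bis(triisopropylsilyloxy)phenyl)-4-[(3-methylbut-2-en-1-yl)oxy]-2-oxo-2H-pyran-3-yl]propan-2-yl}-2-{(2S,4R)-4-[(tert-butyldimethylsilyl)oxy]-5-methyl-2-(prop-1-en-2-yl)hex-5-en-1-yl}-7-methylocta-2,6-dienoate (E/Z mixture) | COC(=O)C(C[C@H](C(C)=C)C[C@@H](O[Si](C)(C)C(C)(C)C)C(C)=C)=C[C@@H](CC=C(C)C)C(C)(C)C1=C(OCC=C(C)C)C=C(c2ccc(O[Si](C(C)C)(C(C)C)C(C)C)c(O[Si](C(C)C)(C(C)C)C(C)C)c2)OC1=O | intermediate
22 | methyl (4R)-4-{2-[6-(3,4-bis(triisopropylsilyloxy)phenyl)-4-[(3-methylbut-2-en-1-yl)oxy]-2-oxo-2H-pyran-3-yl]propan-2-yl}-2-{(2S,4R)-4-[(tert-butyldimethylsilyl)oxy]-5-methyl-2-(prop-1-en-2-yl)hex-5-en-1-yl}-7-methyloct-6-enoate (both C2 epimers) | COC(=O)C(C[C@H](C(C)=C)C[C@@H](O[Si](C)(C)C(C)(C)C)C(C)=C)C[C@@H](CC=C(C)C)C(C)(C)C1=C(OCC=C(C)C)C=C(c2ccc(O[Si](C(C)C)(C(C)C)C(C)C)c(O[Si](C(C)C)(C(C)C)C(C)C)c2)OC1=O | intermediate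
23 | methyl (4R)-4-{2-[(3S)-6-(3,4-bis(triisopropylsilyloxy)phenyl)-3-(3-methylbut-2-en-1-yl)-2,4-dioxo-3,4-dihydro-2H-pyran-3-yl]propan-2-yl}-2-{(2S,4R)-4-[(tert-butyldimethylsilyl)oxy]-5-methyl-2-(prop-1-en-2-yl)hex-5-en-1-yl}-7-methyloct-6-enoate (both C2 epimers) | COC(=O)C(C[C@H](C(C)=C)C[C@@H](O[Si](C)(C)C(C)(C)C)C(C)=C)C[C@@H](CC=C(C)C)C(C)(C)[C@@]1(CC=C(C)C)C(=O)C=C(c2ccc(O[Si](C(C)C)(C(C)C)C(C)C)c(O[Si](C(C)C)(C(C)C)C(C)C)c2)OC1=O | intermediate
24 | methyl 3-{3-[3,4-bis(triisopropylsilyloxy)phenyl]-3-oxopropanoyl}-1-{(2S,4R)-4-[(tert-butyldimethylsilyl)oxy]-5-methyl-2-(prop-1-en-2-yl)hex-5-en-1-yl}-4,4-dimethyl-3,5-bis(3-methylbut-2-en-1-yl)-2-oxocyclohexane-1-carboxylate; ester at C1, ketoacyl group at C3 and prenyl at C5 all cis; present as potassium enolate (not isolated) | COC(=O)[C@@]1(C[C@H](C(C)=C)C[C@@H](O[Si](C)(C)C(C)(C)C)C(C)=C)C[C@@H](CC=C(C)C)C(C)(C)[C@@](CC=C(C)C)(C(=O)CC(=O)c2ccc(O[Si](C(C)C)(C(C)C)C(C)C)c(O[Si](C(C)C)(C(C)C)C(C)C)c2)C1=O | intermediate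
25 | (1R,5R,7R)-3-[3,4-bis(triisopropylsilyloxy)benzoyl]-5-{(2S,4R)-4-[(tert-butyldimethylsilyl)oxy]-5-methyl-2-(prop-1-en-2-yl)hex-5-en-1-yl}-4-hydroxy-8,8-dimethyl-1,7-bis(3-methylbut-2-en-1-yl)bicyclo[3.3.1]non-3-ene-2,9-dione | C=C(C)[C@H](C[C@@H](O[Si](C)(C)C(C)(C)C)C(=C)C)C[C@@]12C[C@@H](CC=C(C)C)C(C)(C)[C@@](CC=C(C)C)(C(=O)C(C(=O)c3ccc(O[Si](C(C)C)(C(C)C)C(C)C)c(O[Si](C(C)C)(C(C)C)C(C)C)c3)=C1O)C2=O | intermediate
26 | (1R,5R,7R)-3-(3,4-dihydroxybenzoyl)-4-hydroxy-5-[(2S,4R)-4-hydroxy-5-methyl-2-(prop-1-en-2-yl)hex-5-en-1-yl]-8,8-dimethyl-1,7-bis(3-methylbut-2-en-1-yl)bicyclo[3.3.1]non-3-ene-2,9-dione | C=C(C)[C@H](C[C@@H](O)C(=C)C)C[C@@]12C[C@@H](CC=C(C)C)C(C)(C)[C@@](CC=C(C)C)(C(=O)C(C(=O)c3ccc(O)c(O)c3)=C1O)C2=O | target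

**Step count and risks**

Total step count: 18. Longest linear sequence: 12 steps (steps 1–7 and 14–18); the side-chain branch (steps 8–13) then 14–18 is 11.

Steps most likely to fail:

1. Step 17 (Proposed new method). The relay may stall after the first ring closure if the stabilised diketone enolate acylates too slowly, the wrong C5 epimer of the Dieckmann product may not be reopened, or the hindered lactone may fragment by retro-Claisen cleavage at C1. Fallback, stepwise and with classical reactions, setting out from 23: NaOMe (1 equiv) in MeOH at 0 °C opens the enol lactone to the open-chain aroylacetyl diester F1; NaH with catalytic MeOH in THF at reflux effects a reversible Dieckmann condensation, and the monocyclic keto ester 24 is now isolated; Mg(OMe)2 in MeOH at reflux then closes C3–C4 by the magnesium-chelate Claisen cyclisation known for 3,5-diketo esters. The fallback returns to the route at 25.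

2. Step 16 (Proposed new method). The prenyl–palladium ion pair may collapse with poor facial selectivity at C1, may return only O-prenylated material because of the strain of the two adjacent quaternary carbons, or may lose isoprene. Fallback by 1,3-chirality transfer, setting out from 22: Pd(PPh3)4 and morpholine remove the O-prenyl group to give the free hydroxypyrone F2; Mitsunobu reaction with (S)-but-3-en-2-ol (PPh3, diisopropyl azodicarboxylate, inversion) gives the (R)-but-3-en-2-yl ether F3; heating in toluene at 110 °C effects the dearomative Claisen rearrangement through a chair transition state with the methyl group equatorial, which places an (E)-but-2-enyl group on the required face of C3 and gives the (3S)-dione F4; cross-metathesis with 2-methyl-2-butene and the second-generation Grubbs catalyst (H2IMes)(PCy3)Cl2Ru=CHPh converts the butenyl into the prenyl group. The fallback returns to the route at 23.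

3. Step 14. The α-branched aldehyde flanked by a quaternary carbon and the α-substituted phosphonate may react too slowly, with enolisation and loss of configuration at C7 as the competing process. Fallback by a different bond, setting out from 12: Wittig reaction with Ph3P=CHCO2Me in toluene at 60 °C gives the unsubstituted E-enoate F5; copper hydride reduction as in step 15 gives the saturated ester F6; its lithium enolate (LiN(i-Pr)2, THF/DMPU, −78 °C) is alkylated at C5 with iodide 18. The fallback returns to the route at 22 and also bypasses step 15.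

**Further compounds**

F1 | step 17 | dimethyl ester from methanolysis of 23: C1 bears CO2Me, the 3-aryl-3-oxopropanoyl group, prenyl and the C8–C5 chain ending in the C5 methyl ester | COC(=O)C(C[C@H](C(C)=C)C[C@@H](O[Si](C)(C)C(C)(C)C)C(C)=C)C[C@@H](CC=C(C)C)C(C)(C)[C@@](CC=C(C)C)(C(=O)CC(=O)c1ccc(O[Si](C(C)C)(C(C)C)C(C)C)c(O[Si](C(C)C)(C(C)C)C(C)C)c1)C(=O)OC
F2 | step 16 | 4-hydroxy-2-pyrone obtained from 22 by loss of the O-prenyl group | COC(=O)C(C[C@H](C(C)=C)C[C@@H](O[Si](C)(C)C(C)(C)C)C(C)=C)C[C@@H](CC=C(C)C)C(C)(C)C1=C(O)C=C(c2ccc(O[Si](C(C)C)(C(C)C)C(C)C)c(O[Si](C(C)C)(C(C)C)C(C)C)c2)OC1=O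
F3 | step 16 | 4-O-[(2R)-but-3-en-2-yl] ether of F2 | COC(=O)C(C[C@H](C(C)=C)C[C@@H](O[Si](C)(C)C(C)(C)C)C(C)=C)C[C@@H](CC=C(C)C)C(C)(C)C1=C(O[C@H](C)C=C)C=C(c2ccc(O[Si](C(C)C)(C(C)C)C(C)C)c(O[Si](C(C)C)(C(C)C)C(C)C)c2)OC1=O
F4 | step 16 | (3S)-3-[(E)-but-2-en-1-yl] analogue of 23 | COC(=O)C(C[C@H](C(C)=C)C[C@@H](O[Si](C)(C)C(C)(C)C)C(C)=C)C[C@@H](CC=C(C)C)C(C)(C)[C@@]1(C/C=C/C)C(=O)C=C(c2ccc(O[Si](C(C)C)(C(C)C)C(C)C)c(O[Si](C(C)C)(C(C)C)C(C)C)c2)OC1=O
F5 | step 14 | methyl (2E)-enoate from 12 and Ph3P=CHCO2Me, without the C5 side chain | COC(=O)/C=C/[C@@H](CC=C(C)C)C(C)(C)C1=C(OCC=C(C)C)C=C(c2ccc(O[Si](C(C)C)(C(C)C)C(C)C)c(O[Si](C(C)C)(C(C)C)C(C)C)c2)OC1=O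
F6 | step 14 | saturated methyl ester from F5, without the C5 side chain | COC(=O)CC[C@@H](CC=C(C)C)C(C)(C)C1=C(OCC=C(C)C)C=C(c2ccc(O[Si](C(C)C)(C(C)C)C(C)C)c(O[Si](C(C)C)(C(C)C)C(C)C)c2)OC1=O
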